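**Remark on the chemistry:** isoflavan numbering is used (chroman O1–C8a = rings A/C, ring B atoms primed, pyran = ring D). The single stereocentre C3 is R by CIP analysis of the given SMILES, and every SMILES below writes it in the same notation as the target.

## Retrosynthetic overview

1. Target 32 ⇐ bis-MOM ether 31 ⇐ o-silylaryl triflate 26 + DMF + (Me2C=CH)2Zn: ring D (the 2,2-dimethylpyran) is built last, with all four of its new bonds formed in one three-component aryne operation.
2. Enabling feature: ring B carries O(C2')–C(C3')–O(C4') on three adjacent carbons. As the C3'≡C4' aryne, the C2' oxygen polarises the triple bond so that the DMF oxygen adds at C4' and carbon at C3'. The O–C(CH3)2–CH=CH–C3' unit of ring D is the ring-closed valence isomer of an o-quinone methide (1-oxatriene).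
3. 26 ⇐ ring C by Mitsunobu O1–C2 closure of triol 24 ⇐ Evans alkylation (C3–C4 bond, sets 3R) of the ring-B arylacetyl imide 21 with the ring-A benzylic bromide 9.
4. Rings A and B both come from 2,4-dihydroxybenzaldehyde by metalation of the C–H between the two oxygens (prenyl for ring A, SiMe3 for ring B). The MOM and carbamate roles are swapped between the two fragments so that one LiAlH4 step frees exactly the three hydroxyls needed.
5. Ring order: A and B (aromatic pool) → C (step 15) → D (step 17).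

Key step: step 17

## Route

Step 1
Reactants: 1 2,4-dihydroxybenzaldehyde
Product: 2 2-hydroxy-4-(methoxymethoxy)benzaldehyde
Conditions: MOMCl (1.05 equiv), K2CO3, acetone, 0 °C to rt
Reagents that add atoms: chloromethyl methyl ether, COCCl
Why: Williamson-type O-alkylation should go to the 4-OH, which is the more acidic phenol, while the 2-OH is held in a hydrogen bond to the formyl group.

Step 2
Reactants: 2 2-hydroxy-4-(methoxymethoxy)benzaldehyde
Product: 3 2-formyl-5-(methoxymethoxy)phenyl N,N-diethylcarbamate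
Conditions: Et2NCOCl, K2CO3, MeCN, 80 °C
Reagents that add atoms: N,N-diethylcarbamoyl chloride, CCN(CC)C(Cl)=O
Why: O-carbamoylation of the remaining phenol installs the strongest ortho-directing group, which is later removed by hydride.

Step 3
Reactants: 3 2-formyl-5-(methoxymethoxy)phenyl N,N-diethylcarbamate
Product: 7 6-formyl-3-(methoxymethoxy)-2-(3-methylbut-2-en-1-yl)phenyl N,N-diethylcarbamate, via amino alkoxide 4 (not isolated), via aryllithium 5 (not isolated), via prenylated amino alkoxide 6 (not isolated)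
Conditions: lithium 4-methylpiperazin-1-ide (from 1-methylpiperazine and n-BuLi), THF, −78 °C; s-BuLi, TMEDA, −78 °C; CuBr·SMe2 (10 mol %), prenyl bromide, −78 to −30 °C; aq. NH4Cl
Reagents that add atoms: 1-bromo-3-methylbut-2-ene, CC(C)=CCBr
Why: the formyl group is masked in situ as its α-amino alkoxide, directed ortho-metalation should then take the only C–H flanked by the carbamate and the MOM ether, and copper-catalysed allylic substitution at the primary carbon of prenyl bromide gives the linear prenyl group before the work-up returns the aldehyde.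

Step 4
Reactants: 7 6-formyl-3-(methoxymethoxy)-2-(3-methylbut-2-en-1-yl)phenyl N,N-diethylcarbamate
Product: 8 6-(hydroxymethyl)-3-(methoxymethoxy)-2-(3-methylbut-2-en-1-yl)phenyl N,N-diethylcarbamate
Conditions: NaBH4, MeOH–THF, 0 °C
Reagents that add atoms: none
Why: borohydride reduction of the aldehyde is chemoselective beside the carbamate, the acetal and the alkene.

Step 5
Reactants: 8 6-(hydroxymethyl)-3-(methoxymethoxy)-2-(3-methylbut-2-en-1-yl)phenyl N,N-diethylcarbamate
Product: 9 6-(bromomethyl)-3-(methoxymethoxy)-2-(3-methylbut-2-en-1-yl)phenyl N,N-diethylcarbamate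
Conditions: CBr4, PPh3, CH2Cl2, 0 °C; used at once without chromatography
Reagents that add atoms: carbon tetrabromide, BrC(Br)(Br)Br
Why: the Appel reaction converts the benzylic alcohol to the bromide under neutral conditions that spare the MOM ether and the prenyl group.

Step 6
Reactants: 1 2,4-dihydroxybenzaldehyde
Product: 10 4-formyl-3-hydroxyphenyl N,N-diethylcarbamate
Conditions: Et2NCOCl (1.0 equiv), K2CO3, MeCN, rt to 50 °C
Reagents that add atoms: N,N-diethylcarbamoyl chloride, CCN(CC)C(Cl)=O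
Why: mono-carbamoylation should again take the more acidic 4-OH that is not hydrogen-bonded, placing the hydride-labile group on the oxygen that later becomes the triflate.

Step 7
Reactants: 10 4-formyl-3-hydroxyphenyl N,N-diethylcarbamate
Product: 11 4-formyl-3-(methoxymethoxy)phenyl N,N-diethylcarbamate
Conditions: MOMCl, i-Pr2NEt, CH2Cl2, 0 °C to reflux
Reagents that add atoms: chloromethyl methyl ether, COCCl
Why: acetal ether formation on the hydrogen-bonded phenol with an amine base is standard for salicylaldehydes.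

Step 8
Reactants: 11 4-formyl-3-(methoxymethoxy)phenyl N,N-diethylcarbamate
Product: 15 4-formyl-3-(methoxymethoxy)-2-(trimethylsilyl)phenyl N,N-diethylcarbamate, via amino alkoxide 12 (not isolated), via aryllithium 13 (not isolated), via silylated amino alkoxide 14 (not isolated)
Conditions: lithium 4-methylpiperazin-1-ide (from 1-methylpiperazine and n-BuLi), THF, −78 °C; s-BuLi, TMEDA, −78 °C; Me3SiCl, −78 °C to rt; aq. NH4Cl
Reagents that add atoms: chlorotrimethylsilane, C[Si](C)(C)Cl
Why: with the aldehyde masked as its α-amino alkoxide, directed ortho-metalation should occur at the C–H between the carbamate and MOM oxygens (two cooperating directors), and silylation there gives the 1,2,3,4-substituted ring B.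

Step 9
Reactants: 15 4-formyl-3-(methoxymethoxy)-2-(trimethylsilyl)phenyl N,N-diethylcarbamate
Product: 16 4-ethenyl-3-(methoxymethoxy)-2-(trimethylsilyl)phenyl N,N-diethylcarbamate
Conditions: Ph3PCH3Br, KOtBu, THF, 0 °C to rt
Reagents that add atoms: methyltriphenylphosphonium bromide, C[P+](c1ccccc1)(c1ccccc1)c1ccccc1.[Br-]
Why: Wittig methylenation of the aryl aldehyde is reliable and leaves the carbamate, acetal and aryl silane untouched.

Step 10
Reactants: 16 4-ethenyl-3-(methoxymethoxy)-2-(trimethylsilyl)phenyl N,N-diethylcarbamate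
Product: 18 4-(2-hydroxyethyl)-3-(methoxymethoxy)-2-(trimethylsilyl)phenyl N,N-diethylcarbamate, via alkylborane 17 (not isolated)
Conditions: 9-BBN, THF, 0 °C to rt; then NaOH, H2O2, 0 °C to rt
Reagents that add atoms: hydrogen peroxide, OO
Why: hydroboration–oxidation of the styrene with the bulky borane gives the anti-Markovnikov primary alcohol, and the aryl–SiMe3 bond is inert to alkaline peroxide.

Step 11
Reactants: 18 4-(2-hydroxyethyl)-3-(methoxymethoxy)-2-(trimethylsilyl)phenyl N,N-diethylcarbamate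
Product: 19 2-[4-(diethylcarbamoyloxy)-2-(methoxymethoxy)-3-(trimethylsilyl)phenyl]acetic acid
Conditions: TEMPO (cat.), PhI(OAc)2, MeCN–H2O, rt
Reagents that add atoms: water, O
Why: nitroxyl-catalysed oxidation with a hypervalent iodine co-oxidant takes the primary alcohol through the aldehyde hydrate to the acid without strong acid or a metal oxidant.

Step 12
Reactants: 19 2-[4-(diethylcarbamoyloxy)-2-(methoxymethoxy)-3-(trimethylsilyl)phenyl]acetic acid
Product: 21 (4R)-4-benzyl-3-{2-[4-(diethylcarbamoyloxy)-2-(methoxymethoxy)-3-(trimethylsilyl)phenyl]acetyl}-1,3-oxazolidin-2-one, via mixed anhydride 20 (not isolated)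
Conditions: t-BuCOCl, Et3N, THF, −20 °C; then (R)-4-benzyl-1,3-oxazolidin-2-one, LiCl, rt
Reagents that add atoms: (R)-4-benzyl-1,3-oxazolidin-2-one, O=C1N[C@H](Cc2ccccc2)CO1
Why: N-acylation of the oxazolidinone through the mixed pivalic anhydride is the standard way to attach the Evans auxiliary to an arylacetic acid.

Step 13
Reactants: 21 (4R)-4-benzyl-3-{2-[4-(diethylcarbamoyloxy)-2-(methoxymethoxy)-3-(trimethylsilyl)phenyl]acetyl}-1,3-oxazolidin-2-one; 9 6-(bromomethyl)-3-(methoxymethoxy)-2-(3-methylbut-2-en-1-yl)phenyl N,N-diethylcarbamate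
Product: 23 (4R)-4-benzyl-3-{(2R)-2-[4-(diethylcarbamoyloxy)-2-(methoxymethoxy)-3-(trimethylsilyl)phenyl]-3-[2-(diethylcarbamoyloxy)-4-(methoxymethoxy)-3-(3-methylbut-2-en-1-yl)phenyl]propanoyl}-1,3-oxazolidin-2-one, via sodium enolate 22 (not isolated)
Conditions: NaN(SiMe3)2, THF, −78 °C; then 9, −78 to −30 °C
Reagents that add atoms: none
Why: Evans alkylation: the sodium-chelated Z-enolate is attacked by the benzylic bromide on the face opposite the benzyl group of the (R)-auxiliary, which sets the future C3 as R.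

Step 14
Reactants: 23 (4R)-4-benzyl-3-{(2R)-2-[4-(diethylcarbamoyloxy)-2-(methoxymethoxy)-3-(trimethylsilyl)phenyl]-3-[2-(diethylcarbamoyloxy)-4-(methoxymethoxy)-3-(3-methylbut-2-en-1-yl)phenyl]propanoyl}-1,3-oxazolidin-2-one
Product: 24 4-{(2R)-1-hydroxy-3-[2-hydroxy-4-(methoxymethoxy)-3-(3-methylbut-2-en-1-yl)phenyl]propan-2-yl}-3-(methoxymethoxy)-2-(trimethylsilyl)phenol
Conditions: LiAlH4, THF, 0 °C to 50 °C; aq. NaOH work-up
Reagents that add atoms: none
Why: hydride reduction cleaves the imide to the primary alcohol and both aryl carbamates to phenols in one operation, while the MOM ethers, the aryl silane, the alkene and the stereocentre (no longer α to a carbonyl once reduced) are not affected.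

Step 15
Reactants: 24 4-{(2R)-1-hydroxy-3-[2-hydroxy-4-(methoxymethoxy)-3-(3-methylbut-2-en-1-yl)phenyl]propan-2-yl}-3-(methoxymethoxy)-2-(trimethylsilyl)phenol
Product: 25 4-[(3R)-7-(methoxymethoxy)-8-(3-methylbut-2-en-1-yl)chroman-3-yl]-3-(methoxymethoxy)-2-(trimethylsilyl)phenol
Conditions: PPh3, DIAD, THF (0.01 M), 0 °C to rt
Reagents that add atoms: none
Why: intramolecular Mitsunobu etherification closes ring C by 6-exo-tet attack of the ring-A phenol on the activated primary carbon; the ring-B phenol is para to the tether and cannot cyclise, and the stereocentre is not involved.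

Step 16
Reactants: 25 4-[(3R)-7-(methoxymethoxy)-8-(3-methylbut-2-en-1-yl)chroman-3-yl]-3-(methoxymethoxy)-2-(trimethylsilyl)phenol
Product: 26 4-[(3R)-7-(methoxymethoxy)-8-(3-methylbut-2-en-1-yl)chroman-3-yl]-3-(methoxymethoxy)-2-(trimethylsilyl)phenyl trifluoromethanesulfonate
Conditions: PhNTf2, DBU, MeCN, rt to 40 °C
Reagents that add atoms: N-phenylbis(trifluoromethanesulfonimide), O=S(=O)(N(c1ccccc1)S(=O)(=O)C(F)(F)F)C(F)(F)F
Why: sulfonylation of the only free phenol with the mild triflimide reagent gives the o-silylaryl triflate without acid that could cleave the MOM ethers or the aryl silane.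

Step 17
Reactants: 26 4-[(3R)-7-(methoxymethoxy)-8-(3-methylbut-2-en-1-yl)chroman-3-yl]-3-(methoxymethoxy)-2-(trimethylsilyl)phenyl trifluoromethanesulfonate
Product: 31 (3R)-7-(methoxymethoxy)-3-[5-(methoxymethoxy)-2,2-dimethyl-2H-chromen-6-yl]-8-(3-methylbut-2-en-1-yl)chroman, via aryne 27 (not isolated), via DMF adduct 28 (not isolated), via allylic aminophenol 29 (not isolated), via vinyl quinone methide 30 (not isolated)
Conditions: (Me2C=CH)2Zn [from Me2C=CHMgBr (2 equiv) and ZnCl2 in THF, MgBrCl precipitated with 1,4-dioxane], CsF, DMF, rt; then AcOH, 90 °C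
Reagents that add atoms: N,N-dimethylformamide, CN(C)C=O; bis(2-methylprop-1-enyl)zinc, CC(C)=C[Zn]C=C(C)C
Why: Proposed new method: fluoride removes the silyl group and expels triflate to give the C3'≡C4' aryne 27, the DMF carbonyl adds across it in a formal [2+2] (O to C4', formyl carbon to C3') and the benzoxete opens to the aminomethylene quinone methide 28, whose iminium-like carbon accepts the 2-methylprop-1-enyl group from zinc to give 29 as its zinc phenoxide; acetic acid and heat then expel dimethylamine to the 1-oxatriene 30, which closes ring D by thermal disrotatory 6π-oxa-electrocyclisation, forming the O–C(CH3)2 bond and the ring-D alkene. The closest known reaction types are the three-component coupling of arynes, DMF and dialkylzincs to o-hydroxybenzylamines and the Petasis-type 2H-chromene synthesis, in which the same kind of allylic aminophenol loses its amine and electrocyclises; what is new is the alkenylzinc partner and the telescoping through to the chromene. The product gains no stereocentre, since the aminated carbon of 29 is transient and becomes sp2, and C3 of the chroman is remote and untouched. The selectivity needed is regiochemical: the inductively withdrawing C2' OMOM group beside the triple bond distorts the aryne so that C4' is the more electrophilic and less hindered terminus, which puts oxygen on C4' and carbon on C3' as the target requires; chemoselectivity rests on DMF being the solvent and on the absence of free OH groups.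

Step 18
Reactants: 31 (3R)-7-(methoxymethoxy)-3-[5-(methoxymethoxy)-2,2-dimethyl-2H-chromen-6-yl]-8-(3-methylbut-2-en-1-yl)chroman
Product: 32 (3R)-3-(5-hydroxy-2,2-dimethyl-2H-chromen-6-yl)-8-(3-methylbut-2-en-1-yl)chroman-7-ol
Conditions: HCl (2 M aq.), MeOH–THF, 40 °C
Reagents that add atoms: none
Why: acid-catalysed acetal methanolysis should remove both aryl MOM ethers under conditions mild enough for the prenyl group and the chromene alkene.

## Compound list

1 | 2,4-dihydroxybenzaldehyde | O=Cc1ccc(O)cc1O | starting material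
2 | 2-hydroxy-4-(methoxymethoxy)benzaldehyde | COCOc1ccc(C=O)c(O)c1 | intermediate
3 | 2-formyl-5-(methoxymethoxy)phenyl N,N-diethylcarbamate | CCN(CC)C(=O)Oc1cc(OCOC)ccc1C=O | intermediate
4 | lithium [2-(diethylcarbamoyloxy)-4-(methoxymethoxy)phenyl](4-methylpiperazin-1-yl)methanolate (amino alkoxide) | [Li+].[O-]C(N1CCN(C)CC1)c1ccc(OCOC)cc1OC(=O)N(CC)CC | intermediate
5 | the same amino alkoxide lithiated at the ring carbon between the carbamate and MOM oxygens (aryllithium) | [Li+].[O-]C(N1CCN(C)CC1)c1ccc(OCOC)c([Li])c1OC(=O)N(CC)CC | intermediate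
6 | lithium [2-(diethylcarbamoyloxy)-4-(methoxymethoxy)-3-(3-methylbut-2-en-1-yl)phenyl](4-methylpiperazin-1-yl)methanolate (prenylated amino alkoxide) | [Li+].[O-]C(N1CCN(C)CC1)c1ccc(OCOC)c(CC=C(C)C)c1OC(=O)N(CC)CC | intermediate
7 | 6-formyl-3-(methoxymethoxy)-2-(3-methylbut-2-en-1-yl)phenyl N,N-diethylcarbamate | CCN(CC)C(=O)Oc1c(CC=C(C)C)c(OCOC)ccc1C=O | intermediate
8 | 6-(hydroxymethyl)-3-(methoxymethoxy)-2-(3-methylbut-2-en-1-yl)phenyl N,N-diethylcarbamate | CCN(CC)C(=O)Oc1c(CC=C(C)C)c(OCOC)ccc1CO | intermediate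
9 | 6-(bromomethyl)-3-(methoxymethoxy)-2-(3-methylbut-2-en-1-yl)phenyl N,N-diethylcarbamate | CCN(CC)C(=O)Oc1c(CC=C(C)C)c(OCOC)ccc1CBr | intermediate
10 | 4-formyl-3-hydroxyphenyl N,N-diethylcarbamate | CCN(CC)C(=O)Oc1ccc(C=O)c(O)c1 | intermediate
11 | 4-formyl-3-(methoxymethoxy)phenyl N,N-diethylcarbamate | CCN(CC)C(=O)Oc1ccc(C=O)c(OCOC)c1 | intermediate
12 | lithium [4-(diethylcarbamoyloxy)-2-(methoxymethoxy)phenyl](4-methylpiperazin-1-yl)methanolate (amino alkoxide) | [Li+].[O-]C(N1CCN(C)CC1)c1ccc(OC(=O)N(CC)CC)cc1OCOC | intermediate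
13 | the same amino alkoxide lithiated at the ring carbon between the carbamate and MOM oxygens (aryllithium) | [Li+].[O-]C(N1CCN(C)CC1)c1ccc(OC(=O)N(CC)CC)c([Li])c1OCOC | intermediate
14 | lithium [4-(diethylcarbamoyloxy)-2-(methoxymethoxy)-3-(trimethylsilyl)phenyl](4-methylpiperazin-1-yl)methanolate (silylated amino alkoxide) | [Li+].[O-]C(N1CCN(C)CC1)c1ccc(OC(=O)N(CC)CC)c([Si](C)(C)C)c1OCOC | intermediate
15 | 4-formyl-3-(methoxymethoxy)-2-(trimethylsilyl)phenyl N,N-diethylcarbamate | CCN(CC)C(=O)Oc1ccc(C=O)c(OCOC)c1[Si](C)(C)C | intermediate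
16 | 4-ethenyl-3-(methoxymethoxy)-2-(trimethylsilyl)phenyl N,N-diethylcarbamate | CCN(CC)C(=O)Oc1ccc(C=C)c(OCOC)c1[Si](C)(C)C | intermediate
17 | 4-[2-(9-borabicyclo[3.3.1]nonan-9-yl)ethyl]-3-(methoxymethoxy)-2-(trimethylsilyl)phenyl N,N-diethylcarbamate (alkylborane) | CCN(CC)C(=O)Oc1ccc(CCB2C3CCCC2CCC3)c(OCOC)c1[Si](C)(C)C | intermediate
18 | 4-(2-hydroxyethyl)-3-(methoxymethoxy)-2-(trimethylsilyl)phenyl N,N-diethylcarbamate | CCN(CC)C(=O)Oc1ccc(CCO)c(OCOC)c1[Si](C)(C)C | intermediate
19 | 2-[4-(diethylcarbamoyloxy)-2-(methoxymethoxy)-3-(trimethylsilyl)phenyl]acetic acid | CCN(CC)C(=O)Oc1ccc(CC(=O)O)c(OCOC)c1[Si](C)(C)C | intermediate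
20 | mixed anhydride of 19 with pivalic acid | CCN(CC)C(=O)Oc1ccc(CC(=O)OC(=O)C(C)(C)C)c(OCOC)c1[Si](C)(C)C | intermediate
21 | (4R)-4-benzyl-3-{2-[4-(diethylcarbamoyloxy)-2-(methoxymethoxy)-3-(trimethylsilyl)phenyl]acetyl}-1,3-oxazolidin-2-one | CCN(CC)C(=O)Oc1ccc(CC(=O)N2[C@H](Cc3ccccc3)COC2=O)c(OCOC)c1[Si](C)(C)C | intermediate
22 | sodium Z-enolate of 21 (O and aryl cis) | [Na+].[O-]/C(=C\c1ccc(OC(=O)N(CC)CC)c([Si](C)(C)C)c1OCOC)N1[C@H](Cc2ccccc2)COC1=O | intermediate
23 | (4R)-4-benzyl-3-{(2R)-2-[4-(diethylcarbamoyloxy)-2-(methoxymethoxy)-3-(trimethylsilyl)phenyl]-3-[2-(diethylcarbamoyloxy)-4-(methoxymethoxy)-3-(3-methylbut-2-en-1-yl)phenyl]propanoyl}-1,3-oxazolidin-2-one | O=C(N1[C@H](Cc2ccccc2)COC1=O)[C@@H](c1ccc(OC(=O)N(CC)CC)c([Si](C)(C)C)c1OCOC)Cc1ccc(OCOC)c(CC=C(C)C)c1OC(=O)N(CC)CC | intermediate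
24 | 4-{(2R)-1-hydroxy-3-[2-hydroxy-4-(methoxymethoxy)-3-(3-methylbut-2-en-1-yl)phenyl]propan-2-yl}-3-(methoxymethoxy)-2-(trimethylsilyl)phenol | OC[C@@H](c1ccc(O)c([Si](C)(C)C)c1OCOC)Cc1ccc(OCOC)c(CC=C(C)C)c1O | intermediate
25 | 4-[(3R)-7-(methoxymethoxy)-8-(3-methylbut-2-en-1-yl)chroman-3-yl]-3-(methoxymethoxy)-2-(trimethylsilyl)phenol | CC(C)=CCc1c(OCOC)ccc2c1OC[C@@H](c1ccc(O)c([Si](C)(C)C)c1OCOC)C2 | intermediate
26 | 4-[(3R)-7-(methoxymethoxy)-8-(3-methylbut-2-en-1-yl)chroman-3-yl]-3-(methoxymethoxy)-2-(trimethylsilyl)phenyl trifluoromethanesulfonate | CC(C)=CCc1c(OCOC)ccc2c1OC[C@@H](c1ccc(OS(=O)(=O)C(F)(F)F)c([Si](C)(C)C)c1OCOC)C2 | intermediate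
27 | ring-B C3'≡C4' aryne: (3R)-7-(methoxymethoxy)-3-[2-(methoxymethoxy)-3,4-didehydrophenyl]-8-(3-methylbut-2-en-1-yl)chroman | CC(C)=CCc1c(OCOC)ccc2c1OC[C@@H](C1=C(OCOC)C#CC=C1)C2 | intermediate
28 | DMF adduct: ring-opened benzoxete, 6-[(dimethylamino)methylidene]cyclohexa-2,4-dien-1-one with OMOM at C5 and the (3R)-chroman-3-yl group at C4 | CC(C)=CCc1c(OCOC)ccc2c1OC[C@@H](C1=C(OCOC)C(=CN(C)C)C(=O)C=C1)C2 | intermediate
29 | 2-[1-(dimethylamino)-3-methylbut-2-en-1-yl]-3-(methoxymethoxy)-4-[(3R)-7-(methoxymethoxy)-8-(3-methylbut-2-en-1-yl)chroman-3-yl]phenol (in the flask as its zinc phenoxide; aminated carbon unspecified) | CC(C)=CCc1c(OCOC)ccc2c1OC[C@@H](c1ccc(O)c(C(C=C(C)C)N(C)C)c1OCOC)C2 | intermediate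
30 | vinyl o-quinone methide: 6-(3-methylbut-2-en-1-ylidene)cyclohexa-2,4-dien-1-one with OMOM at C5 and the (3R)-chroman-3-yl group at C4 | CC(C)=CCc1c(OCOC)ccc2c1OC[C@@H](C1=C(OCOC)C(=CC=C(C)C)C(=O)C=C1)C2 | intermediate
31 | (3R)-7-(methoxymethoxy)-3-[5-(methoxymethoxy)-2,2-dimethyl-2H-chromen-6-yl]-8-(3-methylbut-2-en-1-yl)chroman | CC(C)=CCc1c(OCOC)ccc2c1OC[C@@H](c1ccc3c(c1OCOC)C=CC(C)(C)O3)C2 | intermediate
32 | (3R)-3-(5-hydroxy-2,2-dimethyl-2H-chromen-6-yl)-8-(3-methylbut-2-en-1-yl)chroman-7-ol | CC(C)=CCc1c(O)ccc2c1OC[C@@H](c1ccc3c(c1O)C=CC(C)(C)O3)C2 | target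

## Step count and risks

Total step count: 18 (ring-A fragment 5 steps, ring-B fragment 7 steps, 6 steps after the fragments are joined).

Longest linear sequence: 13 steps (steps 6 to 18, 1 → 10 → 11 → 15 → 16 → 18 → 19 → 21 → 23 → 24 → 25 → 26 → 31 → 32).

Steps most likely to fail:

1. **Step 17** (bears the label). The alkenyl transfer from zinc to the aryne–DMF adduct may be slow, so that the adduct is hydrolysed or takes up a second aryne. The aryl anion may be protonated before it closes onto the formamidinium carbon. The loss of dimethylamine may stall at the aminophenol. Fallback with known chemistry, setting out from 26 and coming back at 31: 26 is treated with CsF in DMF alone and worked up with water, which by the known aryne insertion into the formamide C=O and hydrolysis should give 6-hydroxy-2-(methoxymethoxy)-3-[(3R)-7-(methoxymethoxy)-8-(3-methylbut-2-en-1-yl)chroman-3-yl]benzaldehyde F1. Addition of Me2C=CHMgBr (excess, THF, 0 °C) then gives 2-(1-hydroxy-3-methylbut-2-en-1-yl)-3-(methoxymethoxy)-4-[(3R)-7-(methoxymethoxy)-8-(3-methylbut-2-en-1-yl)chroman-3-yl]phenol F2. Warming F2 in toluene (80 °C, silica or a trace of pyridinium tosylate) dehydrates it to the o-quinone methide, which electrocyclises to 31.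

2. **Step 3**. The aryllithium may undergo anionic carbamoyl migration onto the ring before it is trapped, metalation may be incomplete beside the bulky amino alkoxide, or the allylic substitution may proceed with transposition to the reverse-prenyl isomer. Fallback, setting out from 2 and coming back at 7: O-allylation of 2 with methyl 2-methylbut-3-en-2-yl carbonate and Pd(PPh3)4 (zerovalent palladium, Tsuji–Trost conditions, THF, rt) gives 4-(methoxymethoxy)-2-[(2-methylbut-3-en-2-yl)oxy]benzaldehyde F3. Aromatic Claisen rearrangement (toluene, 110 °C) delivers the prenyl group to the only free ortho position and gives 2-hydroxy-4-(methoxymethoxy)-3-(3-methylbut-2-en-1-yl)benzaldehyde F4. Carbamoylation of F4 as in step 2 (Et2NCOCl, K2CO3, MeCN, 80 °C) gives 7.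

3. **Step 18**. Under protic acid the liberated 7-OH may add across the neighbouring prenyl alkene (ring closure to a dimethylchroman), or the chromene alkene may take up solvent. Fallback, setting out from 31 and coming back at 32: non-protic exchange of the aryl MOM ethers with Me3SiOTf and 2,2'-bipyridyl (CH2Cl2, 0 °C) gives (3R)-3-[2,2-dimethyl-5-(trimethylsilyloxy)-2H-chromen-6-yl]-8-(3-methylbut-2-en-1-yl)-7-(trimethylsilyloxy)chroman F5. The silyl ethers of F5 are then cleaved with K2CO3 in MeOH at rt to give 32.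

## Further compounds

F1 | step 17 | 6-hydroxy-2-(methoxymethoxy)-3-[(3R)-7-(methoxymethoxy)-8-(3-methylbut-2-en-1-yl)chroman-3-yl]benzaldehyde | CC(C)=CCc1c(OCOC)ccc2c1OC[C@@H](c1ccc(O)c(C=O)c1OCOC)C2
F2 | step 17 | 2-(1-hydroxy-3-methylbut-2-en-1-yl)-3-(methoxymethoxy)-4-[(3R)-7-(methoxymethoxy)-8-(3-methylbut-2-en-1-yl)chroman-3-yl]phenol | CC(C)=CCc1c(OCOC)ccc2c1OC[C@@H](c1ccc(O)c(C(O)C=C(C)C)c1OCOC)C2
F3 | step 3 | 4-(methoxymethoxy)-2-[(2-methylbut-3-en-2-yl)oxy]benzaldehyde | COCOc1ccc(C=O)c(OC(C)(C)C=C)c1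
F4 | step 3 | 2-hydroxy-4-(methoxymethoxy)-3-(3-methylbut-2-en-1-yl)benzaldehyde | COCOc1ccc(C=O)c(O)c1CC=C(C)C
F5 | step 18 | (3R)-3-[2,2-dimethyl-5-(trimethylsilyloxy)-2H-chromen-6-yl]-8-(3-methylbut-2-en-1-yl)-7-(trimethylsilyloxy)chroman | CC(C)=CCc1c(O[Si](C)(C)C)ccc2c1OC[C@@H](c1ccc3c(c1O[Si](C)(C)C)C=CC(C)(C)O3)C2
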